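## Retrosynthetic overview

1. The spiro-oxolane (C9–O–C13) is closed last, by acid-catalysed addition of the C13 tertiary alcohol to the C8=C9 alkene of a cis-fused octalin; just before that the 19,6-γ-lactone is closed by transesterification. Ring order: side-chain butyrolactone, then rings A and B together, then the γ-lactone, then the oxolane.
2. Rings A and B: ring B (C5–C6–C7–C8–C9–C10) is cut into a C7=C8–C9=C10 diene and a C5=C6 dienophile joined by the C1–C2–C3–C4 chain of ring A, so one intramolecular Diels–Alder reaction forms C5–C10 and C6–C7 and sets C5, C6 and C10.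
3. Enabling features: C6 carries an oxygen cis to H5, so it can enter as boron on an (E)-alkenylborane made in the flask from an ethynyl group on C4. C20 and H5 are cis, which is the fusion that a diene with its tether on the inside position (C1 cis to C8 across C9=C10) must give. The new C8=C9 alkene then sits where H8 and the ether oxygen are needed.
4. Triene: the tetrasubstituted C9=C10 alkene of defined geometry comes from a β-keto ester (C9 ketone, C20 ester) by C10-alkylation with the C1–C6 iodide, (E)-enol tosylation and Negishi coupling with an isopropenylzinc reagent (C7, C8, C17).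
5. Stereocentres carried in: C4 from an organocatalytic Michael addition of methyl 2-methylacetoacetate to acrolein; C13 from (R)-malic acid by dioxolanone alkylation.

Key step: step 18

Remark (numbering): labdane numbering is used throughout (C19 = carboxyl carbon on C4, C20 = CH2OAc carbon on C10, C16 = side-chain lactone carbonyl); β is the face of C20.
Remark (configuration): read as written, the SMILES places H5, the C6 oxygen, C19 and C20 on the β face (cis-fused rings A/B, H5 trans to H6), with C17 α, the C9 oxygen α and C13 R; the route is built for this configuration.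
Assumption: of the pseudo-enantiomeric cupreine/cupreidine 9-O-aryl ether catalysts, the one that gives (S)-3 is used in step 1.

## Route

Step 1
Reactants: 1 methyl 2-methyl-3-oxobutanoate; 2 acrolein
Product: 3 methyl (2S)-2-acetyl-2-methyl-5-oxopentanoate
Conditions: 9-O-(9-phenanthryl)cupreine or 9-O-(9-phenanthryl)cupreidine (10 mol %, whichever gives (S)-3), CH2Cl2, −25 °C
Reagents that add atoms: none
Why: Organocatalytic Michael addition of an α-substituted β-keto ester to an enal: the quinuclidine deprotonates 1, the 6'-OH binds acrolein, and the catalyst pocket selects the enolate face, which sets the quaternary C4 centre as S.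

Step 2
Reactants: 3 methyl (2S)-2-acetyl-2-methyl-5-oxopentanoate
Product: 4 methyl (2S)-2-acetyl-5,5-dimethoxy-2-methylpentanoate
Conditions: HC(OMe)3, TsOH·H2O (cat.), rt
Reagents that add atoms: trimethyl orthoformate, COC(OC)OC
Why: Acid-catalysed acetalisation is selective for the unhindered aldehyde over the neopentyl-type methyl ketone and masks it against the strong base of step 3.

Step 3
Reactants: 4 methyl (2S)-2-acetyl-5,5-dimethoxy-2-methylpentanoate
Product: 6 methyl (2S)-2-ethynyl-5,5-dimethoxy-2-methylpentanoate, via enol phosphate 5 (not isolated)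
Conditions: LiN(i-Pr)2 (1.1 equiv), THF, −78 °C; ClP(O)(OEt)2, −78 → 0 °C; then LiN(i-Pr)2 (2.3 equiv), −78 °C → rt; aq. NH4Cl
Reagents that add atoms: none
Why: Methyl ketone to terminal alkyne by enol phosphate formation and β-elimination: the methyl group is the only enolisable position and the quaternary centre has no α-hydrogen to lose.

Step 4
Reactants: 6 methyl (2S)-2-ethynyl-5,5-dimethoxy-2-methylpentanoate
Product: 8 methyl (2S)-2-ethynyl-5-hydroxy-2-methylpentanoate, via aldehyde 7 (not isolated)
Conditions: 1 M HCl, THF, rt; then NaHCO3 to pH 7, NaBH4, MeOH, 0 °C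
Reagents that add atoms: water, O
Why: Acetal hydrolysis followed at once by borohydride reduction of the aldehyde, which leaves the hindered methyl ester and the alkyne untouched.

Step 5
Reactants: 8 methyl (2S)-2-ethynyl-5-hydroxy-2-methylpentanoate
Product: 9 methyl (2S)-2-ethynyl-5-iodo-2-methylpentanoate
Conditions: I2, PPh3, imidazole, CH2Cl2, 0 °C → rt
Reagents that add atoms: iodine, II
Why: Appel-type iodination of a primary alcohol under neutral conditions.

Step 6
Reactants: 10 (R)-malic acid
Product: 11 [(2R,4R)-2-tert-butyl-5-oxo-1,3-dioxolan-4-yl]acetic acid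
Conditions: t-BuCHO, TsOH·H2O (cat.), H2SO4 (cat.), pentane, reflux, water separator; crystallisation
Reagents that add atoms: pivalaldehyde, CC(C)(C)C=O
Why: Acetalisation of the α-hydroxy acid unit gives the cis-dioxolanone as the thermodynamic, crystalline product, so the C13 configuration is stored in the acetal centre.

Step 7
Reactants: 11 [(2R,4R)-2-tert-butyl-5-oxo-1,3-dioxolan-4-yl]acetic acid; 12 propargyl bromide
Product: 13 [(2R,4R)-2-tert-butyl-5-oxo-4-(prop-2-yn-1-yl)-1,3-dioxolan-4-yl]acetic acid
Conditions: LiN(SiMe3)2 (2.2 equiv), THF, −78 °C; then 12, −78 → −20 °C; aq. HCl work-up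
Reagents that add atoms: none
Why: Self-regeneration of stereocentres: the carboxylate/enolate dianion is alkylated anti to the tert-butyl group, so the propargyl group takes the place of the former hydrogen and C13 is set with overall retention.

Step 8
Reactants: 13 [(2R,4R)-2-tert-butyl-5-oxo-4-(prop-2-yn-1-yl)-1,3-dioxolan-4-yl]acetic acid
Product: 16 (3R)-3-hydroxy-3-(prop-2-yn-1-yl)oxolan-2-one, via mixed anhydride 14 (not isolated), via hydroxyethyl acetal 15 (not isolated)
Conditions: i-BuOCOCl, N-methylmorpholine, THF, −15 °C; NaBH4, H2O, 0 °C; then 1 M HCl, rt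
Reagents that add atoms: none
Why: Mixed-anhydride activation lets NaBH4 reduce only the free carboxyl group in the presence of the alkyne, and the primary alcohol then transacylates onto the dioxolanone carbonyl under acid with loss of pivalaldehyde to give the five-membered lactone.

Step 9
Reactants: 16 (3R)-3-hydroxy-3-(prop-2-yn-1-yl)oxolan-2-one
Product: 17 (3R)-3-(prop-2-yn-1-yl)-3-(triethylsilyloxy)oxolan-2-one
Conditions: Et3SiOTf, 2,6-lutidine, CH2Cl2, −78 → 0 °C
Reagents that add atoms: triethylsilyl trifluoromethanesulfonate, CC[Si](CC)(CC)OS(=O)(=O)C(F)(F)F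
Why: Silyl triflate silylation of a hindered tertiary alcohol; the ether later prevents sulfonylation and oxa-Michael addition of this oxygen.

Step 10
Reactants: 17 (3R)-3-(prop-2-yn-1-yl)-3-(triethylsilyloxy)oxolan-2-one
Product: 19 3-[(3R)-2-oxo-3-(triethylsilyloxy)oxolan-3-yl]propanal, via alkenylborane 18 (not isolated)
Conditions: Cy2BH (from BH3·SMe2 and cyclohexene, 1.2 equiv), THF, 0 °C; then 30% H2O2, aq. NaOAc, 0 °C → rt
Reagents that add atoms: hydrogen peroxide, OO
Why: Anti-Markovnikov hydroboration of a terminal alkyne with a hindered dialkylborane stops at the alkenylborane, whose buffered oxidation gives the aldehyde.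

Step 11
Reactants: 19 3-[(3R)-2-oxo-3-(triethylsilyloxy)oxolan-3-yl]propanal; 20 tert-butyl diazoacetate
Product: 21 tert-butyl 3-oxo-5-[(3R)-2-oxo-3-(triethylsilyloxy)oxolan-3-yl]pentanoate
Conditions: SnCl2 (10 mol %), CH2Cl2, rt
Reagents that add atoms: none
Why: Roskamp homologation: SnCl2-promoted addition of the diazo ester to the aldehyde, 1,2-hydride shift and loss of N2 give the β-keto ester directly.

Step 12
Reactants: 21 tert-butyl 3-oxo-5-[(3R)-2-oxo-3-(triethylsilyloxy)oxolan-3-yl]pentanoate; 9 methyl (2S)-2-ethynyl-5-iodo-2-methylpentanoate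
Product: 22 tert-butyl 2-[(4S)-4-(methoxycarbonyl)-4-methylhex-5-yn-1-yl]-3-oxo-5-[(3R)-2-oxo-3-(triethylsilyloxy)oxolan-3-yl]pentanoate (both C10 epimers)
Conditions: K2CO3, acetone, 55 °C
Reagents that add atoms: none
Why: C-alkylation of a β-keto ester with a primary iodide under weak base; the new C10 centre becomes sp2 in step 13, so its configuration is irrelevant.

Step 13
Reactants: 22 tert-butyl 2-[(4S)-4-(methoxycarbonyl)-4-methylhex-5-yn-1-yl]-3-oxo-5-[(3R)-2-oxo-3-(triethylsilyloxy)oxolan-3-yl]pentanoate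
Product: 23 tert-butyl (2E)-2-[(4S)-4-(methoxycarbonyl)-4-methylhex-5-yn-1-yl]-3-(tosyloxy)-5-[(3R)-2-oxo-3-(triethylsilyloxy)oxolan-3-yl]pent-2-enoate
Conditions: TsCl, N-methylimidazole, Et3N, MeCN, 0 °C → rt
Reagents that add atoms: 4-toluenesulfonyl chloride, Cc1ccc(cc1)S(Cl)(=O)=O
Why: Stereoselective enol tosylation of an α-substituted β-keto ester: without a chelating metal the ammonium enolate is sulfonylated as the E isomer (tosylate trans to the ester), which fixes the later tether-cis-to-isopropenyl geometry.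

Step 14
Reactants: 23 tert-butyl (2E)-2-[(4S)-4-(methoxycarbonyl)-4-methylhex-5-yn-1-yl]-3-(tosyloxy)-5-[(3R)-2-oxo-3-(triethylsilyloxy)oxolan-3-yl]pent-2-enoate
Product: 24 tert-butyl (2E)-2-[(4S)-4-(methoxycarbonyl)-4-methylhex-5-yn-1-yl]-4-methyl-3-{2-[(3R)-2-oxo-3-(triethylsilyloxy)oxolan-3-yl]ethyl}penta-2,4-dienoate
Conditions: CH2=C(CH3)ZnBr (from CH2=C(CH3)MgBr and ZnBr2, 2.5 equiv), Pd(OAc)2 (5 mol %), SPhos (10 mol %), THF, 50 °C
Reagents that add atoms: isopropenylzinc bromide, CC(=C)[Zn]Br
Why: Negishi coupling of an activated enol tosylate proceeds with retention of alkene geometry, and the organozinc tolerates the lactone, esters, silyl ether and terminal alkyne.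

Step 15
Reactants: 24 tert-butyl (2E)-2-[(4S)-4-(methoxycarbonyl)-4-methylhex-5-yn-1-yl]-4-methyl-3-{2-[(3R)-2-oxo-3-(triethylsilyloxy)oxolan-3-yl]ethyl}penta-2,4-dienoate
Product: 26 (2E)-2-[(4S)-4-(methoxycarbonyl)-4-methylhex-5-yn-1-yl]-4-methyl-3-{2-[(3R)-2-oxo-3-(triethylsilyloxy)oxolan-3-yl]ethyl}penta-2,4-dienoic acid, via trimethylsilyl ester 25 (not isolated)
Conditions: Me3SiOTf, 2,6-lutidine, CH2Cl2, 0 °C; then pH 5 aqueous work-up
Reagents that add atoms: none
Why: Silyl triflate cleavage of a tert-butyl ester (loss of isobutene, then hydrolysis of the silyl ester) spares the methyl ester, lactone and silyl ether and avoids protic acid at the dienoate.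

Step 16
Reactants: 26 (2E)-2-[(4S)-4-(methoxycarbonyl)-4-methylhex-5-yn-1-yl]-4-methyl-3-{2-[(3R)-2-oxo-3-(triethylsilyloxy)oxolan-3-yl]ethyl}penta-2,4-dienoic acid
Product: 28 (2E)-2-[(4S)-4-(methoxycarbonyl)-4-methylhex-5-yn-1-yl]-4-methyl-3-{2-[(3R)-2-oxo-3-(triethylsilyloxy)oxolan-3-yl]ethyl}penta-2,4-dien-1-ol, via mixed anhydride 27 (not isolated)
Conditions: i-BuOCOCl, N-methylmorpholine, THF, −15 °C; then NaBH4, THF/H2O, 0 °C
Reagents that add atoms: none
Why: Reduction of the mixed carbonic anhydride by NaBH4 gives the allylic alcohol under conditions that leave the methyl ester and the lactone intact, which a direct aluminium hydride reduction of the ester would not.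

Step 17
Reactants: 28 (2E)-2-[(4S)-4-(methoxycarbonyl)-4-methylhex-5-yn-1-yl]-4-methyl-3-{2-[(3R)-2-oxo-3-(triethylsilyloxy)oxolan-3-yl]ethyl}penta-2,4-dien-1-ol
Product: 29 (2E)-2-[(4S)-4-(methoxycarbonyl)-4-methylhex-5-yn-1-yl]-4-methyl-3-{2-[(3R)-2-oxo-3-(triethylsilyloxy)oxolan-3-yl]ethyl}penta-2,4-dien-1-yl acetate
Conditions: Ac2O, pyridine, DMAP (cat.), CH2Cl2, 0 °C
Reagents that add atoms: acetic anhydride, CC(=O)OC(C)=O
Why: Standard acylation of the primary allylic alcohol installs the C20 acetate of the target while the tertiary alcohol is silyl-protected.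

Step 18
Reactants: 29 (2E)-2-[(4S)-4-(methoxycarbonyl)-4-methylhex-5-yn-1-yl]-4-methyl-3-{2-[(3R)-2-oxo-3-(triethylsilyloxy)oxolan-3-yl]ethyl}penta-2,4-dien-1-yl acetate
Product: 32 methyl (13R)-20-acetoxy-6β-hydroxy-13-(triethylsilyloxy)-5β-labd-8-en-16,15-olid-19-oate, via alkenylborane 30 (not isolated), via cycloadduct borane 31 (not isolated)
Conditions: Cy2BH (from BH3·SMe2 and cyclohexene, 1.15 equiv), THF, 0 °C, then 50 °C (degassed, BHT); then 30% H2O2, aq. NaOAc, 0 °C → rt
Reagents that add atoms: hydrogen peroxide, OO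
Why: Proposed new method: syn-hydroboration of the hindered terminal alkyne gives the (E)-alkenyl(dicyclohexyl)borane 30, whose vacant boron p orbital makes it an electron-poor dienophile that should undergo a concerted suprafacial intramolecular [4+2] cycloaddition with the tetrasubstituted diene below 60 °C, after which the C6–B bond is oxidised with retention; the closest known reactions are intermolecular Diels–Alder reactions of alkenyl-dialkylboranes and thermal type-1 intramolecular Diels–Alder reactions of deca-1,7,9-trienes, not yet combined on a carbon-tethered triene. Ring A (C1–C5, C10) closes through the four-carbon tether by the C5–C10 bond in the fused mode, and ring B is the cyclohexene of the cycloaddition, closed by C5–C10 and C6–C7. Because C1 is cis to C8 on the diene terminus (inside position), the tether can reach the dienophile only in the exo-tether geometry, which puts the outside CH2OAc group and H5 on the same face and fixes the cis ring fusion at C10 and C5. The E geometry of the alkenylborane, kept by the suprafacial addition (boron endo) and by the retentive oxidation, places the C6 oxygen cis to H5. The absolute sense comes from the C4 centre: in the chair-like tether the smaller, planar CO2Me group should take the pseudo-axial site syn to C20 and the methyl group the pseudo-equatorial one, so C19, C20, H5 and O6 end on one face. The step needs chemoselective hydroboration, secured by the bulky dialkylborane that attacks a terminal alkyne far faster than the 1,1-disubstituted end of a hindered diene, and a temperature below that of the 1,5-hydrogen shift open to a diene with an inside alkyl group, secured by the high dienophilicity of the borane.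

Step 19
Reactants: 32 methyl (13R)-20-acetoxy-6β-hydroxy-13-(triethylsilyloxy)-5β-labd-8-en-16,15-olid-19-oate
Product: 33 (13R)-20-acetoxy-13-(triethylsilyloxy)-5β-labd-8-ene-19,6β:16,15-diolide
Conditions: PPTS (20 mol %), 4 Å molecular sieves, toluene, 80 °C
Reagents that add atoms: none
Why: Acid-catalysed intramolecular transesterification: the 6β-hydroxyl and the C19 ester are both on the β face, the sieves remove methanol to drive closure of the strained γ-lactone, and PPTS is too weak to protonate the C8=C9 alkene.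

Step 20
Reactants: 33 (13R)-20-acetoxy-13-(triethylsilyloxy)-5β-labd-8-ene-19,6β:16,15-diolide
Product: 35 (13R)-20-acetoxy-9α,13-epoxy-5β,8βH-labdane-19,6β:16,15-diolide (CNP0298733.1), via tertiary alcohol 34 (not isolated)
Conditions: HF·pyridine, THF, 0 °C → rt; evaporate; then TfOH (10 mol %), CH2Cl2, −40 → −10 °C
Reagents that add atoms: none
Why: Brønsted-acid-catalysed intramolecular hydroalkoxylation (5-exo, Markovnikov): after desilylation the C13 hydroxyl should add to C9 in an anti fashion, the proton entering C8 from the convex β face and the oxygen entering C9 from the α face, which sets H8 β, C17 α and O9 α.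

## Compound list

1 | methyl 2-methyl-3-oxobutanoate | CC(=O)C(C)C(=O)OC | starting material
2 | acrolein | C=CC=O | starting material
3 | methyl (2S)-2-acetyl-2-methyl-5-oxopentanoate | O=CCC[C@](C(C)=O)(C)C(=O)OC | intermediate
4 | methyl (2S)-2-acetyl-5,5-dimethoxy-2-methylpentanoate | COC(OC)CC[C@](C(C)=O)(C)C(=O)OC | intermediate
5 | methyl (2S)-2-{1-[(diethoxyphosphoryl)oxy]ethenyl}-5,5-dimethoxy-2-methylpentanoate (enol phosphate) | COC(OC)CC[C@](C(=C)OP(=O)(OCC)OCC)(C)C(=O)OC | intermediate
6 | methyl (2S)-2-ethynyl-5,5-dimethoxy-2-methylpentanoate | COC(OC)CC[C@](C#C)(C)C(=O)OC | intermediate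
7 | methyl (2S)-2-ethynyl-2-methyl-5-oxopentanoate (aldehyde) | O=CCC[C@](C#C)(C)C(=O)OC | intermediate
8 | methyl (2S)-2-ethynyl-5-hydroxy-2-methylpentanoate | OCCC[C@](C#C)(C)C(=O)OC | intermediate
9 | methyl (2S)-2-ethynyl-5-iodo-2-methylpentanoate | ICCC[C@](C#C)(C)C(=O)OC | intermediate
10 | (R)-malic acid | O[C@H](CC(=O)O)C(=O)O | starting material
11 | [(2R,4R)-2-tert-butyl-5-oxo-1,3-dioxolan-4-yl]acetic acid (cis acetal) | OC(=O)C[C@H]1O[C@@H](C(C)(C)C)OC1=O | intermediate
12 | propargyl bromide | BrCC#C | starting material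
13 | [(2R,4R)-2-tert-butyl-5-oxo-4-(prop-2-yn-1-yl)-1,3-dioxolan-4-yl]acetic acid | C#CC[C@]1(CC(=O)O)O[C@@H](C(C)(C)C)OC1=O | intermediate
14 | mixed isobutyl carbonic anhydride of 13 | C#CC[C@]1(CC(=O)OC(=O)OCC(C)C)O[C@@H](C(C)(C)C)OC1=O | intermediate
15 | (2R,5R)-2-tert-butyl-5-(2-hydroxyethyl)-5-(prop-2-yn-1-yl)-1,3-dioxolan-4-one | C#CC[C@]1(CCO)O[C@@H](C(C)(C)C)OC1=O | intermediate
16 | (3R)-3-hydroxy-3-(prop-2-yn-1-yl)oxolan-2-one | C#CC[C@]1(CCOC1=O)O | intermediate
17 | (3R)-3-(prop-2-yn-1-yl)-3-(triethylsilyloxy)oxolan-2-one | C#CC[C@]1(CCOC1=O)O[Si](CC)(CC)CC | intermediate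
18 | (E)-alkenyl(dicyclohexyl)borane from 17 | B(/C=C/C[C@]1(CCOC1=O)O[Si](CC)(CC)CC)(C1CCCCC1)C1CCCCC1 | intermediate
19 | 3-[(3R)-2-oxo-3-(triethylsilyloxy)oxolan-3-yl]propanal | O=CCC[C@]1(CCOC1=O)O[Si](CC)(CC)CC | intermediate
20 | tert-butyl diazoacetate | CC(C)(C)OC(=O)C=[N+]=[N-] | starting material
21 | tert-butyl 3-oxo-5-[(3R)-2-oxo-3-(triethylsilyloxy)oxolan-3-yl]pentanoate | CC(C)(C)OC(=O)CC(=O)CC[C@]1(CCOC1=O)O[Si](CC)(CC)CC | intermediate
22 | tert-butyl 2-[(4S)-4-(methoxycarbonyl)-4-methylhex-5-yn-1-yl]-3-oxo-5-[(3R)-2-oxo-3-(triethylsilyloxy)oxolan-3-yl]pentanoate (C10 epimers) | CC(C)(C)OC(=O)C(CCC[C@](C#C)(C)C(=O)OC)C(=O)CC[C@]1(CCOC1=O)O[Si](CC)(CC)CC | intermediate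
23 | (E)-enol tosylate of 22 (tosylate trans to the ester) | CC(C)(C)OC(=O)/C(CCC[C@](C#C)(C)C(=O)OC)=C(/OS(=O)(=O)c1ccc(C)cc1)CC[C@]1(CCOC1=O)O[Si](CC)(CC)CC | intermediate
24 | tert-butyl (2E)-dienoate (isopropenyl cis to the C1 chain) | CC(C)(C)OC(=O)/C(CCC[C@](C#C)(C)C(=O)OC)=C(/C(C)=C)CC[C@]1(CCOC1=O)O[Si](CC)(CC)CC | intermediate
25 | trimethylsilyl ester of 26 | C[Si](C)(C)OC(=O)/C(CCC[C@](C#C)(C)C(=O)OC)=C(/C(C)=C)CC[C@]1(CCOC1=O)O[Si](CC)(CC)CC | intermediate
26 | (2E)-dienoic acid | OC(=O)/C(CCC[C@](C#C)(C)C(=O)OC)=C(/C(C)=C)CC[C@]1(CCOC1=O)O[Si](CC)(CC)CC | intermediate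
27 | mixed isobutyl carbonic anhydride of 26 | CC(C)COC(=O)OC(=O)/C(CCC[C@](C#C)(C)C(=O)OC)=C(/C(C)=C)CC[C@]1(CCOC1=O)O[Si](CC)(CC)CC | intermediate
28 | (2E)-dienol (C20 alcohol) | OC/C(CCC[C@](C#C)(C)C(=O)OC)=C(/C(C)=C)CC[C@]1(CCOC1=O)O[Si](CC)(CC)CC | intermediate
29 | (2E)-dienyl acetate with ethynyl group on C4 (cycloaddition precursor) | CC(=O)OC/C(CCC[C@](C#C)(C)C(=O)OC)=C(/C(C)=C)CC[C@]1(CCOC1=O)O[Si](CC)(CC)CC | intermediate
30 | (E)-alkenyl(dicyclohexyl)borane from 29 | CC(=O)OC/C(CCC[C@](/C=C/B(C1CCCCC1)C1CCCCC1)(C)C(=O)OC)=C(/C(C)=C)CC[C@]1(CCOC1=O)O[Si](CC)(CC)CC | intermediate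
31 | cycloadduct: 6β-(dicyclohexylboryl) analogue of 32 | CC(=O)OC[C@]12CCC[C@](C)(C(=O)OC)[C@H]1[C@H](B(C3CCCCC3)C3CCCCC3)CC(C)=C2CC[C@]3(CCOC3=O)O[Si](CC)(CC)CC | intermediate
32 | methyl (13R)-20-acetoxy-6β-hydroxy-13-(triethylsilyloxy)-5β-labd-8-en-16,15-olid-19-oate | CC(=O)OC[C@]12CCC[C@](C)(C(=O)OC)[C@H]1[C@H](O)CC(C)=C2CC[C@]3(CCOC3=O)O[Si](CC)(CC)CC | intermediate
33 | (13R)-20-acetoxy-13-(triethylsilyloxy)-5β-labd-8-ene-19,6β:16,15-diolide | CC(=O)OC[C@@]12CCC[C@]3(C)C(=O)O[C@H](CC(C)=C1CC[C@]1(CCOC1=O)O[Si](CC)(CC)CC)[C@@H]23 | intermediate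
34 | (13R)-20-acetoxy-13-hydroxy-5β-labd-8-ene-19,6β:16,15-diolide | CC(=O)OC[C@@]12CCC[C@]3(C)C(=O)O[C@H](CC(C)=C1CC[C@]1(CCOC1=O)O)[C@@H]23 | intermediate
35 | (13R)-20-acetoxy-9α,13-epoxy-5β,8βH-labdane-19,6β:16,15-diolide (CNP0298733.1) | CC(=O)OC[C@@]12CCC[C@]3(C)C(=O)O[C@H](C[C@@H](C)[C@]14CC[C@]1(CCOC1=O)O4)[C@@H]23 | target

## Step count and risks

Total steps: 20. Longest linear sequence: 15 steps (steps 6–20, from (R)-malic acid); the C1–C6 fragment (steps 1–5) joins at step 12.

Steps most likely to fail: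

1. Step 18 (proposed new method). What may go wrong: the borane may also add to the 1,1-disubstituted end of the diene, the cycloaddition may be too slow to outrun decay of the alkenylborane, or facial selectivity with respect to C4 may be poor. The fallback sets out from 29 and comes back at 32. Cp2Zr(H)Cl-catalysed hydroboration of the alkyne with pinacolborane (Et3N cat., CH2Cl2, rt) should give the isolable (E)-alkenylboronic acid pinacol ester F1. F1 is then heated (o-dichlorobenzene, BHT, 150–160 °C) in a thermal intramolecular Diels–Alder reaction of an alkenylboronic ester, the same inside-tether geometry enforcing the cis fusion, to give the cycloadduct pinacol boronate F2. Oxidation of F2 with NaBO3·4H2O in THF/H2O gives 32.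

2. Step 20. What may go wrong: protonation and oxygen attack across the other face of the C8=C9 alkene, 6-endo closure onto C8, or cationic rearrangement under strong acid. The fallback sets out from 33 and comes back at 35. HF·pyridine gives the tertiary alcohol 34, isolated this time. Iodoetherification (I2, NaHCO3, MeCN, 0 °C) should close the oxolane under kinetic control by anti addition through the iodonium ion to the 8β-iodo spiro ether F3. Radical deiodination (Bu3SnH, AIBN, toluene, 80 °C) then delivers hydrogen to C8 from the less hindered β face and gives 35.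

3. Step 1. What may go wrong: low enantioselectivity with an acyclic α-methyl β-keto ester, a weakly organised donor, which would erode the absolute configuration of C4 and with it C5, C6 and C10. The fallback sets out from 1 and comes back at 4. Condensation of 1 with L-valine tert-butyl ester (BF3·OEt2 cat., benzene, water separator) gives the chiral enamino ester F4. Its lithio derivative (LiN(i-Pr)2, −78 °C, solvent set chosen for the S centre: toluene/HMPA or THF) is alkylated with 3-iodo-1,1-dimethoxypropane in an auxiliary-controlled enamine alkylation to the α-alkylated imine F5. Buffered hydrolysis (aq. AcOH/NaOAc) releases the auxiliary and gives 4.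

Further compounds

F1 | step 18 | (E)-alkenylboronic acid pinacol ester from 29 | CC(=O)OC/C(CCC[C@](/C=C/B1OC(C)(C)C(C)(C)O1)(C)C(=O)OC)=C(/C(C)=C)CC[C@]1(CCOC1=O)O[Si](CC)(CC)CC
F2 | step 18 | cycloadduct pinacol boronate (6β-boryl analogue of 32) | CC(=O)OC[C@]12CCC[C@](C)(C(=O)OC)[C@H]1[C@H](B3OC(C)(C)C(C)(C)O3)CC(C)=C2CC[C@]3(CCOC3=O)O[Si](CC)(CC)CC
F3 | step 20 | 8β-iodo spiro ether (8-iodo analogue of 35) | CC(=O)OC[C@@]12CCC[C@]3(C)C(=O)O[C@H](C[C@@](I)(C)[C@]14CC[C@]1(CCOC1=O)O4)[C@@H]23
F4 | step 1 | enamino ester of 1 with L-valine tert-butyl ester | C/C(N[C@@H](C(C)C)C(=O)OC(C)(C)C)=C(\C)C(=O)OC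
F5 | step 1 | α-alkylated imine (valine tert-butyl ester imine of 4) | COC(OC)CC[C@](C(C)=N[C@@H](C(C)C)C(=O)OC(C)(C)C)(C)C(=O)OC
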